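The earlier runs and the new flask were generated by integration from invented constants, and the scatter is random.

The target is counted in two runs: the delta flask, still being followed, and the earlier beta run.

| flask | substrate | reagent in the second phase | remark | time | volume of the second phase over the first |
|---|---|---|---|---|---|
| delta | 20 mM | 2 equiv | the very flask that is asked about, followed so far |  |  |
| beta | 30 mM | 2 equiv | run made earlier |  |  |
| flask | 20 mM | 2.00 equiv |  | 1.0 h | 0.50 |

- delta (time / min: target / %): 2.00: 0; 4.00: 1.0; 6.00: 0.9; 8.00: 3.9; 10.0: 6.3
- beta (time / min: target / %): 2.00: 0; 4.00: 0.4; 6.00: 3.6; 12.0: 7.1; 25.0: 18.1

(standard deviation of a reading: 1 percentage point)

- in the second phase: reagent in the second phase; everything else is in the first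
- charges count per volume of the first phase; a concentration in a rate is the amount of a species over the volume of its own phase; every rate counts per litre of the first phase
- the numbers in the tables scatter with a standard deviation of 1 percentage point
- the earlier runs hold the two phases in the same ratio of volumes as the flask asked about

- target at 1.0 h, in percent of the substrate charged
- the change that raises the amount of target at 1.0 h, in percent of the substrate charged most ("none" if none brings more than 2 percentage points) (maple / alder / none)
- amount of target at 1.0 h, in percent of the substrate charged, after alder

- maple: doubling the amount of reagent in the second phase, all else as stated
- alder: doubling the transfer coefficient of the reagent in the second phase, all else as stated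

In the delta flask the target reads nothing at 2.00 min and 1.0% at 4.00 min, so the reckoning here takes a lag of about 3.00 min while reagent crosses over. The second time is the substrate's lifetime once reagent stands beside it. If the rate is first order in substrate and in that reagent, the reagent concentration sets a pseudo-first-order constant. Beta's last reading, 18.1% at 25.0 min, gives a lifetime of 110 min. Equivalents and volume ratio are equal, so reagent should follow the charge, and this flask's substrate lifetime, the reciprocal of its pseudo-first-order constant, is 165 min. Delta's few readings, with their scatter of 1 percentage point, cannot test that scaling.

The lag is far shorter than the lifetime. The target at 1.0 h then comes to 29.2%. Maple, shortening the lifetime by a factor of 2, gives 49.9%. Alder, shortening the lag by that factor, gives 29.9%.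

The forecast differs on the yields: 41%, maple, and 70% after alder, its grounds being that the runs' common percent rate “points to transfer-limited supply”.

The simulation gives 29.5%, maple with a gain of 21 points, and 30.8% after alder.

    reagent in the reaction phase ⇌ reagent in the second phase, rate k1*([reagent in the reaction phase] - [reagent in the second phase]/K1) per volume of the first phase (partition coefficient = 1.20, kL = 3.90 h⁻¹)
    substrate + reagent in the reaction phase → target (k = 17.0 M⁻¹ h⁻¹)

The hour of the reading is short beside the lifetime of 165 min, and this flask stands at 29.5% because of that hour together with the wearing away of reagent in the second phase. The run without that wearing away gives 55.6% at 1.0 h, and the flask read at 10.0 h holds 93.5%. Lag and lifetime put the same flask, left until 2.5 h, at 59.0% of target, and it holds 56.9%.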